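## Retrosynthetic overview

1. Target acid 16 ⇐ oxidation of primary alcohol 15 ⇐ diimide reduction of the C4=C5 bond of 3,6-dihydro-1,2-dioxine 14 (sets C4).
2. Dioxine ring of 14 (the only ring made; both C–O bonds at once) ⇐ [4+2] cycloaddition of singlet oxygen to (3E,5E)-dienol 13; the diene geometry fixes the C3/C6 cis relationship.
3. Dienol 13 ⇐ C4–C5 bond by one-pot Zr-catalysed carboalumination of alkyne 7 and Pd cross-coupling with (E)-vinyl iodide 10 (from pent-3-yn-1-ol by hydrozirconation–iodination).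
4. Alkyne 7 ⇐ (S)-3-bromo-2-methylpropan-1-ol 2 (the only purchased stereocentre, it becomes C2' of the side chain) by Cu-catalysed Grignard coupling with 1, then iodide and acetylide.
5. Ring order: the benzene ring is bought; the 1,2-dioxane ring is formed once, in step 6.

Assumption: (7-bromoheptyl)benzene 1, (S)-3-bromo-2-methylpropan-1-ol 2 and pent-3-yn-1-ol 8 are bought; target = 2-[(3S,4S,6R)-4,6-dimethyl-6-[(2R)-2-methyl-10-phenyldecyl]-1,2-dioxan-3-yl]acetic acid.

## Route

Step 1
Reactants: 1 (7-bromoheptyl)benzene; 2 (S)-3-bromo-2-methylpropan-1-ol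
Product: 5 (R)-2-methyl-10-phenyldecan-1-ol, via 7-phenylheptylmagnesium bromide 3 (not isolated), via chloromagnesium (S)-3-bromo-2-methylpropan-1-olate 4 (not isolated)
Conditions: 1, Mg, THF, 40 °C; 2, MeMgCl (1.0 equiv), THF, −20 °C; combine, Li2CuCl4 (3 mol %), NMP (4 equiv), 0 °C → rt; 1 M HCl
Reagents that add atoms: none
Why: Kochi-type Cu-catalysed sp3–sp3 coupling of a primary Grignard reagent with the primary bromide (OH masked as its magnesium alkoxide) leaves the stereocentre untouched, so it is carried over from 2 (S becomes R only because the CIP priorities change).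

Step 2
Reactants: 5 (R)-2-methyl-10-phenyldecan-1-ol
Product: 6 (R)-1-iodo-2-methyl-10-phenyldecane
Conditions: I2, PPh3, imidazole, CH2Cl2, 0 °C → rt
Reagents that add atoms: iodine, II
Why: Appel-type iodination is an SN2 displacement at the primary carbon and does not involve the adjacent stereocentre.

Step 3
Reactants: 6 (R)-1-iodo-2-methyl-10-phenyldecane
Product: 7 (R)-4-methyl-12-phenyldodec-1-yne
Conditions: HC≡CLi·H2NCH2CH2NH2 (2 equiv), DMSO, 15 °C → rt
Reagents that add atoms: lithium acetylide–ethylenediamine complex, [Li]C#C.NCCN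
Why: SN2 alkylation of lithium acetylide by the primary iodide in DMSO gives the terminal alkyne with the β-stereocentre unchanged.

Step 4
Reactants: 8 pent-3-yn-1-ol
Product: 10 (E)-4-iodopent-3-en-1-ol, via O-zirconated (E)-alkenylzirconocene 9 (not isolated)
Conditions: Cp2Zr(H)Cl (2.3 equiv), THF, rt → 45 °C; then I2, 0 °C; 1 M HCl
Reagents that add atoms: iodine, II
Why: In this hydrozirconation–iodination the first equivalent of Schwartz reagent turns OH into the Zr alkoxide, the second adds H–Zr syn and equilibrates Zr to the less hindered methyl-bearing carbon, and iodinolysis with retention gives the (E)-2-iodo-2-alkene.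

Step 5
Reactants: 7 (R)-4-methyl-12-phenyldodec-1-yne; 10 (E)-4-iodopent-3-en-1-ol
Product: 13 (3E,5E,8R)-4,6,8-trimethyl-16-phenylhexadeca-3,5-dien-1-ol, via (E)-alkenyldimethylalane 11 (not isolated), via dimethylaluminium (E)-4-iodopent-3-en-1-olate 12 (not isolated)
Conditions: 7, Me3Al (2.5 equiv), Cp2ZrCl2 (25 mol %), CH2Cl2, rt; then 12 [10, Me3Al (1.0 equiv), THF, 0 °C], ZnCl2 (0.5 equiv), Pd(PPh3)4 (5 mol %), THF, rt; 1 M HCl, 0 °C
Reagents that add atoms: trimethylaluminium, C[Al](C)C
Why: Negishi Zr-catalysed carboalumination adds Me–Al syn to the terminal alkyne (Al terminal), and the Pd/Zn-catalysed cross-coupling of the alkenylalane with the vinyl iodide proceeds with retention at both sp2 carbons, giving the (3E,5E)-diene.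

Step 6
Reactants: 13 (3E,5E,8R)-4,6,8-trimethyl-16-phenylhexadeca-3,5-dien-1-ol
Product: 14 2-[(3S,6R)-4,6-dimethyl-6-[(2R)-2-methyl-10-phenyldecyl]-3,6-dihydro-1,2-dioxin-3-yl]ethan-1-ol
Conditions: O2, hν (white LED), tetraphenylporphyrin (1 mol %), CH2Cl2, −20 °C; preparative HPLC, no amine bases
Reagents that add atoms: oxygen, O=O
Why: The [4+2] cycloaddition of singlet oxygen to the s-cis (E,E)-diene is suprafacial, so the two outside groups (C3 CH2CH2OH and C6 CH2R) end up cis and only the (3S,6R) and (3R,6S) rings can form; the side-chain stereocentre is too remote to bias the diene faces (about 1:1 expected), so 14 is separated from its (3R,6S,2'R) diastereomer.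

Step 7
Reactants: 14 2-[(3S,6R)-4,6-dimethyl-6-[(2R)-2-methyl-10-phenyldecyl]-3,6-dihydro-1,2-dioxin-3-yl]ethan-1-ol
Product: 15 2-[(3S,4S,6R)-4,6-dimethyl-6-[(2R)-2-methyl-10-phenyldecyl]-1,2-dioxan-3-yl]ethan-1-ol
Conditions: KO2CN=NCO2K (20–30 equiv, portions), AcOH (slow addition), MeOH/CH2Cl2, 0 °C → rt, 48 h, one recycle
Reagents that add atoms: none
Why: Diimide reduction transfers H2 in a concerted syn fashion without touching the O–O bond, and it approaches the ring alkene from the face carrying only C3–H and C6–CH3, which places the C4 methyl cis to the C3 and C6 chains (4S).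

Step 8
Reactants: 15 2-[(3S,4S,6R)-4,6-dimethyl-6-[(2R)-2-methyl-10-phenyldecyl]-1,2-dioxan-3-yl]ethan-1-ol
Product: 16 2-[(3S,4S,6R)-4,6-dimethyl-6-[(2R)-2-methyl-10-phenyldecyl]-1,2-dioxan-3-yl]acetic acid
Conditions: TEMPO (20 mol %), PhI(OAc)2 (2.5 equiv), MeCN/H2O 1:1, rt
Reagents that add atoms: water, O
Why: Oxoammonium (TEMPO/PhI(OAc)2) oxidation takes the primary alcohol through the aldehyde hydrate to the acid under mildly acidic conditions that leave the dialkyl peroxide and all four stereocentres untouched.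

## Compound list

1 | (7-bromoheptyl)benzene | BrCCCCCCCc1ccccc1 | starting material
2 | (S)-3-bromo-2-methylpropan-1-ol | C[C@H](CBr)CO | starting material
3 | 7-phenylheptylmagnesium bromide | Br[Mg]CCCCCCCc1ccccc1 | intermediate
4 | chloromagnesium (S)-3-bromo-2-methylpropan-1-olate | C[C@H](CBr)CO[Mg]Cl | intermediate
5 | (R)-2-methyl-10-phenyldecan-1-ol | C[C@H](CCCCCCCCc1ccccc1)CO | intermediate
6 | (R)-1-iodo-2-methyl-10-phenyldecane | C[C@H](CCCCCCCCc1ccccc1)CI | intermediate
7 | (R)-4-methyl-12-phenyldodec-1-yne | C[C@H](CCCCCCCCc1ccccc1)CC#C | intermediate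
8 | pent-3-yn-1-ol | CC#CCCO | starting material
9 | chlorobis(cyclopentadienyl)zirconium (E)-4-[chlorobis(cyclopentadienyl)zirconio]pent-3-en-1-olate (Cp drawn σ-bonded) | C/C(=C\CCO[Zr](Cl)(C1C=CC=C1)C1C=CC=C1)[Zr](Cl)(C1C=CC=C1)C1C=CC=C1 | intermediate
10 | (E)-4-iodopent-3-en-1-ol | C/C(I)=C\CCO | intermediate
11 | [(1E,4R)-2,4-dimethyl-12-phenyldodec-1-en-1-yl]dimethylalumane | C[C@H](CCCCCCCCc1ccccc1)C/C(C)=C/[Al](C)C | intermediate
12 | dimethylaluminium (E)-4-iodopent-3-en-1-olate | C/C(I)=C\CCO[Al](C)C | intermediate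
13 | (3E,5E,8R)-4,6,8-trimethyl-16-phenylhexadeca-3,5-dien-1-ol | OCC/C=C(\C)/C=C(\C)/C[C@H](C)CCCCCCCCc1ccccc1 | intermediate
14 | 2-[(3S,6R)-4,6-dimethyl-6-[(2R)-2-methyl-10-phenyldecyl]-3,6-dihydro-1,2-dioxin-3-yl]ethan-1-ol | C[C@H](CCCCCCCCc1ccccc1)C[C@]1(C)C=C(C)[C@H](CCO)OO1 | intermediate
15 | 2-[(3S,4S,6R)-4,6-dimethyl-6-[(2R)-2-methyl-10-phenyldecyl]-1,2-dioxan-3-yl]ethan-1-ol | C[C@H](CCCCCCCCc1ccccc1)C[C@]1(C)C[C@H](C)[C@H](CCO)OO1 | intermediate
16 | 2-[(3S,4S,6R)-4,6-dimethyl-6-[(2R)-2-methyl-10-phenyldecyl]-1,2-dioxan-3-yl]acetic acid | C[C@H](CCCCCCCCc1ccccc1)C[C@]1(C)C[C@H](C)[C@H](CC(=O)O)OO1 | target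

## Step count

Total steps: 8. Longest linear sequence: 7 (steps 1, 2, 3, 5, 6, 7, 8); step 4 is a one-step side branch.

## Three steps most likely to fail

**Step 7 (diimide reduction).** The ring alkene is trisubstituted and flanked by a quaternary carbon, so diimide will be slow and conversion may stall; the facial preference is expected to be moderate only. Fallback, setting out from 14 and coming back at 15: replace the concerted diimide transfer by a radical hydrogen-atom-transfer hydrogenation (Mn(dpm)3 cat., PhSiH3, t-BuOOH, i-PrOH, rt, short reaction time). Trisubstituted alkenes are the best substrates for this chemistry. H• adds to C5 and the tertiary C4 radical is quenched from the less hindered face, the same face diimide would use. Attack of that radical on the endocyclic O–O bond is geometrically poor, but cleavage of the peroxide by the reduced metal is the risk to watch. No new compound is made.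

**Step 6 (singlet-oxygen [4+2]).** Two problems are expected. Schenck ene reaction at the allylic CH3/CH2 groups competes with the cycloaddition. The remote stereocentre gives essentially no facial bias, so at most half of the cycloadduct is 14 and the two diastereomers may be hard to separate as alcohols. Fallback, setting out from 13 and coming back at 16: oxidise first (CrO3/H2SO4, acetone, 0 °C) to (3E,5E,8R)-4,6,8-trimethyl-16-phenylhexadeca-3,5-dienoic acid F5. Photooxygenate this acid (rose bengal, O2, hν, MeOH/CH2Cl2, 0 °C); 4,6-dimethyl-3,5-dienoic acids are, to my recollection, the substrate class with the closest precedent for this cycloaddition. Separate 2-[(3S,6R)-4,6-dimethyl-6-[(2R)-2-methyl-10-phenyldecyl]-3,6-dihydro-1,2-dioxin-3-yl]acetic acid F6 from its (3R,6S) diastereomer by reversed-phase HPLC. Reduce F6 with diimide as in step 7 to give 16 directly.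

**Step 5 (one-pot carboalumination / cross-coupling).** Both coupling partners are hindered (β,β-disubstituted alkenylalane, α-methyl vinyl iodide) and the iodide carries a free OH masked only as an aluminium alkoxide; protodealumination or homocoupling could dominate. Fallback, setting out from 7 and coming back at 13: build the second trisubstituted alkene by a second carboalumination instead of a cross-coupling with 10. Carboaluminate 7 as before and quench alane 11 with I2 to isolate (1E,4R)-1-iodo-2,4-dimethyl-12-phenyldodec-1-ene F1. Couple it with ethynylzinc bromide (ethynylmagnesium bromide, ZnBr2, Pd(PPh3)4, THF) to give (3E,6R)-4,6-dimethyl-14-phenyltetradec-3-en-1-yne F2. Carboaluminate F2 (Me3Al, Cp2ZrCl2) to [(1E,3E,6R)-2,4,6-trimethyl-14-phenyltetradeca-1,3-dien-1-yl]dimethylalumane F3. Treat with n-BuLi to form lithium butyl[(1E,3E,6R)-2,4,6-trimethyl-14-phenyltetradeca-1,3-dien-1-yl]dimethylaluminate F4, which opens ethylene oxide with retention to give 13.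

## Further compounds

F1 | step 5 | (1E,4R)-1-iodo-2,4-dimethyl-12-phenyldodec-1-ene | C[C@H](CCCCCCCCc1ccccc1)C/C(C)=C/I
F2 | step 5 | (3E,6R)-4,6-dimethyl-14-phenyltetradec-3-en-1-yne | C[C@H](CCCCCCCCc1ccccc1)C/C(C)=C/C#C
F3 | step 5 | [(1E,3E,6R)-2,4,6-trimethyl-14-phenyltetradeca-1,3-dien-1-yl]dimethylalumane | C[C@H](CCCCCCCCc1ccccc1)C/C(C)=C/C(C)=C/[Al](C)C
F4 | step 5 | lithium butyl[(1E,3E,6R)-2,4,6-trimethyl-14-phenyltetradeca-1,3-dien-1-yl]dimethylaluminate | [Li+].CCCC[Al-](C)(C)/C=C(C)/C=C(C)/C[C@H](C)CCCCCCCCc1ccccc1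
F5 | step 6 | (3E,5E,8R)-4,6,8-trimethyl-16-phenylhexadeca-3,5-dienoic acid | OC(=O)C/C=C(\C)/C=C(\C)/C[C@H](C)CCCCCCCCc1ccccc1
F6 | step 6 | 2-[(3S,6R)-4,6-dimethyl-6-[(2R)-2-methyl-10-phenyldecyl]-3,6-dihydro-1,2-dioxin-3-yl]acetic acid | C[C@H](CCCCCCCCc1ccccc1)C[C@]1(C)C=C(C)[C@H](CC(=O)O)OO1
F0 | step 7 | none | none
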